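Readings and results come from a simulation on assumed constants; noise was put on by code.

Time was the first item: the meeting had to say what stands in the flask at 15 d, and it had the west run, charged with half the free monomer at the same loading of initiator.

| flask | free monomer | initiator | remark | time |
|---|---|---|---|---|
| west | 10 mM | 0.2 mol% | run made earlier |  |
| flask | 20 mM | 0.2 mol% |  | 15 d |

west run (percent of the free monomer charged)

| time / d | free monomer / % | over-reaction product / % | monomer in chains / % |
|---|---|---|---|
| 0.833 | 0.6 | 73.1 | 23.2 |
| 1.67 | 0.2 | 91.1 | 3.4 |
| 2.50 | 0.7 | 91.1 | 1.0 |
| 4.00 | 0.3 | 95.7 | 1.3 |
| 5.00 | 0.4 | 95.0 | 0 |

(readings scatter by 1 percentage point)

- percent here means free monomer units held: one homo dimer counts as two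
- the numbers in the tables scatter with a standard deviation of 1 percentage point
- reactions considered so far: 2 free monomer -> homo dimer; free monomer + living end -> monomer in chains + living end; monomer in chains -> over-reaction product; free monomer + initiator -> living end + monomer in chains
- the reaction counts as stopped when no species that holds the free monomer changes by six tenths of a point or more over the second half of the time
- no earlier run changes the charge of initiator; that part of a forecast is a guess

1. why nothing more happens at 15 d, or that something still does (forward and back rates have come level / no working catalyst is left / it is still moving / all of the free monomer has reacted)
2. how much of the free monomer has reacted by 15 d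
3. how much over-reaction product there is at 15 d, in percent of the free monomer charged
4. amount of monomer in chains if the flask were left three thousand times as long, in percent of the free monomer charged

The first speaker read monomer in chains in the west run falling from 23.2% to 3.4% between the first two readings. That gives a first-order constant of 2.29 d⁻¹ and a half-life of 0.302 d, far shorter than the time asked, so she expected the chains in the flask to have turned into over-reaction product well before the end.

The second speaker went to the blackboard and divided one rate by the other so that time dropped out. The rate to homo dimer goes with [free monomer] squared, the rate into chains with [free monomer] times [living end] or [initiator], so their quotient goes with [free monomer] over [living end] or [initiator], and doubling the charge at fixed loading leaves it unchanged at each conversion.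

By 1.67 d free monomer in the west run reads 0.2%, and from there on over-reaction product and monomer in chains together average 94.7%. She took the gap as homo dimer and read 0.0565 as the split, the units of free monomer going to homo dimer per unit going into chains, a selectivity factor carrying the scatter of those readings. She therefore committed to 94.7% of over-reaction product in the flask.

The forecast differed slightly from her figure. It gave 95.5% of over-reaction product, conversion 99.8%, 0% of monomer in chains for the flask left standing, and the end as all of the free monomer has reacted, holding that “their selectivity stays the same”.

In the flask all of the free monomer has reacted, with conversion 100%, over-reaction product at 93.9%, and 0% of monomer in chains when left standing.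

    2 free monomer → homo dimer (k = 1.40 L mol⁻¹ h⁻¹)
    free monomer + living end → monomer in chains + living end, rate k2*[living end]*[free monomer] (k = 12000 L mol⁻¹ h⁻¹)
    monomer in chains → over-reaction product (k = 0.0960 h⁻¹)
    free monomer + initiator → living end + monomer in chains (k = 320 L mol⁻¹ h⁻¹)

Homo dimer in the flask stands at 6.15% at 15.0 d, which makes the flask's split 0.0655. The neighbour is charged with the same free monomer and 0.05 mol% of initiator, and its living end stands at 0.0100 mM against 0.0400 mM in the flask. Carrying the split as [free monomer] over [living end], the split read in the west run, 0.0565, times 4.00 gives 0.226 for the neighbour, hence 81.6% of over-reaction product. The neighbour, with 0% of its free monomer left, holds 18.5% of homo dimer and 81.5% of over-reaction product.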